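The aryl-bearing decalin (rings A' and B') is cut at C4'–C5' and C10'–C9'. This leaves the hydroxylated decalin with its C11–C12 tether as intact (+)-manool, because quaternary C4', with axial C12 arm, equatorial methyl and ring carbon C3', is manool C13 once its tertiary C–O bond is replaced by C5' with inversion. One Lewis-acid step on a cis-13,14-oxirane makes both bonds, closes rings A' and B' and sets C4', C5', C10' and C9'. Its precursor is an open chain: 8-O-silylated labdane, cis-trisubstituted oxirane (C4'–C3'), E-C5'=C10' alkene and a Z-silyl enol ether at C8'=C9' carrying the 2,5-dimethoxybenzyl group.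

Key step: step 16

Locants: the hydroxylated decalin is numbered as a labdane (C1–C17, side chain from C11); the aryl-bearing decalin as a drim-7-ene with primes (C1'–C10', benzylic C11'). C4' and C3' are C13 and C14 of manool.

Assumption: the target is made as the neutral bis(hydrogen sulfate) that is drawn; it is liberated from its pyridinium salt by cation exchange in the cold and freeze-dried at once.

Step 1
Reactants: 1 (+)-manool
Product: 2 (13R)-13-hydroxy-8-oxo-15,17-dinorlabdan-14-al
Conditions: O3, CH2Cl2–MeOH, −78 °C; Me2S, −78 °C → rt; crude product dried by toluene azeotrope and used at once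
Reagents that add atoms: ozone [O-][O+]=O
Why: Ozonolysis with reductive work-up cleaves the 8(17)-methylidene and the vinyl group to the hindered 8-ketone and a non-enolisable α-hydroxy aldehyde without touching C5, C9, C10 or C13, and the product is not purified because α-hydroxy aldehydes dimerise and this one can close to a lactol.

Step 2
Reactants: 3 6-methylhept-5-en-2-one
Product: 4 2-methyl-2-(4-methylpent-3-en-1-yl)-1,3-dioxolane
Conditions: HOCH2CH2OH, p-TsOH (cat.), benzene, reflux, Dean–Stark
Reagents that add atoms: ethylene glycol OCCO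
Why: Acid-catalysed ketalisation with azeotropic removal of water masks the methyl ketone (future C8') for the organometallic steps.

Step 3
Reactants: 4 dioxolane of 6-methylhept-5-en-2-one
Product: 5 (E)-2-methyl-5-(2-methyl-1,3-dioxolan-2-yl)pent-2-en-1-ol
Conditions: SeO2 (cat.), t-BuOOH, CH2Cl2, rt
Reagents that add atoms: tert-butyl hydroperoxide CC(C)(C)OO
Why: SeO2 allylic oxidation (ene reaction, then [2,3]-sigmatropic shift) attacks the methyl group trans to the chain of a trisubstituted alkene, so the E-allylic alcohol forms and the geometry of the later C5'=C10' alkene is fixed here.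

Step 4
Reactants: 5 E-allylic alcohol
Product: 6 (E)-2-methyl-5-(2-methyl-1,3-dioxolan-2-yl)pent-2-enal
Conditions: MnO2, CH2Cl2, rt
Reagents that add atoms: none
Why: MnO2 oxidises only the allylic alcohol, without E/Z isomerisation, and converges any enal already formed in step 3 (allylic alcohol oxidation).

Step 5
Reactants: 6 E-enal
Product: 7 (E)-2-methyl-2-(4-methylhexa-3,5-dien-1-yl)-1,3-dioxolane
Conditions: Ph3PCH3Br, KOt-Bu, THF, 0 °C → rt
Reagents that add atoms: methyltriphenylphosphonium bromide C[P+](c1ccccc1)(c1ccccc1)c1ccccc1.[Br-]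
Why: Wittig methylenation with the unstabilised ylide converts the aldehyde into the terminal vinyl group (future C2') and leaves the trisubstituted E-alkene and the ketal untouched.

Step 6
Reactants: 7 E-diene
Product: 8 (E)-3-methyl-6-(2-methyl-1,3-dioxolan-2-yl)hex-3-en-1-ol
Conditions: disiamylborane (from BH3·THF and 2-methylbut-2-ene), THF, 0 °C; NaOH, H2O2, 0 °C → rt
Reagents that add atoms: hydrogen peroxide OO
Why: The bulky dialkylborane adds anti-Markovnikov only to the monosubstituted terminal alkene of the diene, and oxidation gives the homoallylic alcohol with the E-alkene intact (selective hydroboration–oxidation).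

Step 7
Reactants: 8 homoallylic alcohol
Product: 9 (E)-2-(6-iodo-4-methylhex-3-en-1-yl)-2-methyl-1,3-dioxolane
Conditions: I2, PPh3, imidazole, CH2Cl2, 0 °C
Reagents that add atoms: iodine II
Why: Appel-type iodination of the primary alcohol through its alkoxyphosphonium salt proceeds under imidazole-buffered conditions that spare the dioxolane.

Step 8
Reactants: 9 E-homoallylic iodide; 2 keto aldehyde
Product: 13 (8S,13R,14R)-8,13,14-triol ketal, via homoallyllithium 10 (not isolated), via homoallylmagnesium bromide 11 (not isolated), via diol ketone 12 (not isolated)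
Conditions: 9, t-BuLi (2 equiv), Et2O, −78 °C; MgBr2·OEt2, −78 → 0 °C; added at −78 °C to 2 pre-treated with 2,4,6-Me3C6H2MgBr (1 equiv) in THF; then MeMgBr (excess), −78 → 0 °C; aq. NH4Cl; chromatography
Reagents that add atoms: methylmagnesium bromide C[Mg]Br
Why: Iodine–lithium exchange and transmetalation give the Grignard reagent, which at −78 °C adds only to the aldehyde of the bromomagnesium 13-alkoxide through a five-membered chelate, entering C14 on the side of the C13 methyl group (anti to C12) to give the 14R carbinol; the excess MeMgBr then adds to the 8-ketone from the equatorial α face because the axial face is blocked by the syn-axial C10 methyl group, which sets the axial 8β-OH, and doing both additions in one flask keeps the diol ketone from closing to its internal bicyclic ketal, with minor epimers removed at the triol (chelation-controlled Grignard addition, then 1,2-addition to a ketone).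

Step 9
Reactants: 13 triol ketal
Product: 14 13,14-cyclic carbonate with free 8-OH
Conditions: 1,1'-carbonyldiimidazole, DMAP (cat.), toluene, 70 °C
Reagents that add atoms: 1,1'-carbonyldiimidazole O=C(n1ccnc1)n1ccnc1
Why: The reagent acylates the secondary 14-OH and the adjacent tertiary 13-OH closes the five-membered ring, so the isolated and hindered 8-OH remains the only free hydroxyl (cyclic carbonate formation).

Step 10
Reactants: 14 cyclic carbonate
Product: 15 8-O-triethylsilyl cyclic carbonate ketal
Conditions: Et3SiOTf, 2,6-lutidine, CH2Cl2, −78 → 0 °C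
Reagents that add atoms: triethylsilyl trifluoromethanesulfonate CC[Si](CC)(CC)OS(=O)(=O)C(F)(F)F
Why: The silyl triflate with a hindered pyridine base silylates the crowded axial tertiary 8-OH, and placing this step before any oxirane or enone exists removes the danger of Lewis-acid opening of the later epoxide (silylation of a tertiary alcohol).

Step 11
Reactants: 15 silylated carbonate ketal
Product: 16 methyl ketone (C8'=O) with carbonate and silyl ether retained
Conditions: PPTS, acetone–H2O, 50 °C
Reagents that add atoms: water O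
Why: Mild acid-catalysed hydrolysis of the dioxolane frees the methyl ketone, while the cyclic carbonate, the hindered tertiary silyl ether and the trisubstituted alkene should survive (ketal hydrolysis).

Step 12
Reactants: 16 carbonate methyl ketone; 17 2,5-dimethoxybenzaldehyde
Product: 19 (13R,14R)-13,14-diol E-aryl enone 8-O-triethylsilyl ether, via diol methyl ketone 18 (not isolated)
Conditions: NaOH (aq.), EtOH, rt; then 17, rt
Reagents that add atoms: none
Why: Hydroxide first saponifies the cyclic carbonate and then promotes a Claisen–Schmidt condensation, which under base occurs at the methyl group (C9') of the methyl ketone and gives the conjugated E-enone after loss of water.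

Step 13
Reactants: 19 diol aryl enone
Product: 20 (14R)-14-O-mesylate
Conditions: MsCl, Et3N, CH2Cl2, −20 °C
Reagents that add atoms: methanesulfonyl chloride CS(=O)(=O)Cl
Why: The sulfonyl chloride reacts with the only secondary hydroxyl (C14), because the tertiary 13-OH is too hindered at low temperature (selective sulfonylation).

Step 14
Reactants: 20 hydroxy mesylate
Product: 21 (13R,14S)-cis-13,14-oxirane aryl enone
Conditions: K2CO3, MeOH, 0 °C → rt
Reagents that add atoms: none
Why: The 13-alkoxide displaces the neighbouring mesylate intramolecularly with inversion at C14 and retention at C13, which places C12 and C2' cis on the oxirane (Williamson-type epoxide closure).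

Step 15
Reactants: 21 oxirane aryl enone
Product: 22 cyclisation precursor with cis-oxirane, E-alkene and Z-triethylsilyl enol ether
Conditions: Et3SiH, RhCl(PPh3)3 (cat.), benzene, 60 °C; filtration through Et3N-deactivated silica
Reagents that add atoms: triethylsilane CC[SiH](CC)CC
Why: Rhodium-catalysed hydrosilylation of an enone with a monohydrosilane adds 1,4 through the s-cis conformer and so gives the regiodefined Z-silyl enol ether (O cis to C11', C7' trans to C11') under neutral conditions that do not touch the oxirane.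

Step 16
Reactants: 22 cyclisation precursor
Product: 23 3'β-hydroxy-8'-oxo bis-decalin 8-O-triethylsilyl ether
Conditions: MeAlCl2 (hexanes), CH2Cl2, high dilution, −90 → −78 °C; Et3N, then aq. potassium sodium tartrate
Reagents that add atoms: none
Why: MeAlCl2 binds the oxirane oxygen and the tertiary C4'–O bond lengthens while C5' of the E-alkene attacks from the rear; the tertiary C10' cation so formed is taken by C9' of the silyl enol ether, and the silyloxocarbenium ion gives up Et3Si to chloride to leave the C8' ketone. The closest known reaction type is the MeAlCl2-promoted cyclisation of epoxy polyenes terminated by a silyl enol ether, which gives trans-fused hydroxy ketones. Ring A' closes by C4'–C5' bond formation, 6-endo at both the oxirane and the alkene, and ring B' closes by C10'–C9' bond formation, 6-endo at the enol ether, each through a chair. C4' is fixed by inversion of manool C13 (C12 arm axial, methyl equatorial) and the oxygen stays equatorial on C3'; anti addition across the E-alkene in the chair–chair fold gives 5'α-H and 10'β-CH3; the Z enol ether places C11' equatorial on C9', which is also the stable epimer next to the ketone. The step needs concerted anti opening at C4' instead of a free cation, a hydride shift or capture by O8: the cis-oxirane, E-alkene and Z-enol ether geometries pre-set the fold, the bulky silyl group on the crowded axial O8 blocks closure to the 8,13-ether, and the enol ether ends the cascade before the arene or a methoxy oxygen can trap a C8' cation.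

Step 17
Reactants: 23 hydroxy ketone
Product: 24 3'-O-(imidazol-1-ylthiocarbonyl) derivative
Conditions: 1,1'-thiocarbonyldiimidazole, DMAP, ClCH2CH2Cl, 80 °C
Reagents that add atoms: 1,1'-thiocarbonyldiimidazole S=C(n1ccnc1)n1ccnc1
Why: The equatorial secondary 3'-OH, the only free hydroxyl, is thioacylated under forcing conditions to give the radical precursor (first stage of a Barton–McCombie deoxygenation).

Step 18
Reactants: 24 thiocarbonylimidazolide
Product: 25 3'-deoxy 8'-ketone
Conditions: Bu3SnH, AIBN (cat.), toluene, 110 °C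
Reagents that add atoms: none
Why: Addition of the tin radical to the thiocarbonyl group and β-scission release the secondary C3' radical, which takes hydrogen from the tin hydride, so the carbinol that steered the fold is erased while the ketone and silyl ether are inert (Barton–McCombie deoxygenation).

Step 19
Reactants: 25 8'-ketone
Product: 26 Δ7'-enol triflate
Conditions: KN(SiMe3)2, THF, −78 °C; PhNTf2, −78 → 0 °C
Reagents that add atoms: N-phenylbis(trifluoromethanesulfonimide) O=S(=O)(N(c1ccccc1)S(=O)(=O)C(F)(F)F)C(F)(F)F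
Why: The bulky amide base removes the accessible C7' proton kinetically instead of the hindered C9' methine, and O-sulfonylation of the enolate fixes the alkene at C7'=C8' (regioselective enol triflate formation).

Step 20
Reactants: 26 enol triflate
Product: 27 8'-methyl-Δ7' alkene 8-O-triethylsilyl ether
Conditions: MeMgBr, Fe(acac)3 (cat.), THF–NMP, −30 → 0 °C
Reagents that add atoms: methylmagnesium bromide C[Mg]Br
Why: Iron-catalysed cross-coupling of the alkenyl triflate with the methyl Grignard reagent replaces the triflate by CH3 without moving the alkene, and the ethers do not react at low temperature (Kumada-type coupling).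

Step 21
Reactants: 27 silyl ether
Product: 28 hydroquinone dimethyl ether of the aglycone
Conditions: Bu4NF, THF, 50 °C
Reagents that add atoms: none
Why: Fluoride cleaves the Si–O bond of the hindered tertiary silyl ether on warming and leaves the aryl methyl ethers and the alkene untouched (desilylation).

Step 22
Reactants: 28 aglycone dimethyl ether
Product: 30 free hydroquinone, via benzoquinone 29 (not isolated)
Conditions: (NH4)2Ce(NO3)6, MeCN–H2O, 0 °C; Et2O extract shaken with aq. Na2S2O4 under Ar; used at once
Reagents that add atoms: water O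
Why: Tetravalent cerium oxidises the 1,4-dimethoxyarene in two one-electron steps, with ipso attack of water and loss of methanol, to the quinone, and dithionite reduces the quinone during work-up, so the air-sensitive hydroquinone is made just before use (oxidative demethylation, then quinone reduction).

Step 23
Reactants: 30 hydroquinone
Product: 31 target CNP0471499.2
Conditions: SO3·pyridine (excess), pyridine, rt, Ar; H+-form cation-exchange resin, H2O–MeOH, 0 °C; freeze-drying
Reagents that add atoms: sulfur trioxide–pyridine complex [O-]S(=O)(=O)[n+]1ccccc1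
Why: The amine complex of SO3 sulfates both phenolic oxygens but not the hindered axial tertiary 8-OH, and cold cation exchange turns the pyridinium salt into the bis(hydrogen sulfate) (O-sulfation of phenols).

Compound list

1 | (+)-manool, (13R)-labda-8(17),14-dien-13-ol | C=C[C@](C)(O)CC[C@@H]1[C@@]2(C)CCCC(C)(C)[C@@H]2CCC1=C | starting material
2 | (13R)-13-hydroxy-8-oxo-15,17-dinorlabdan-14-al | O=C[C@](C)(O)CC[C@@H]1[C@@]2(C)CCCC(C)(C)[C@@H]2CCC1=O | intermediate
3 | 6-methylhept-5-en-2-one | CC(C)=CCCC(C)=O | starting material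
4 | 2-methyl-2-(4-methylpent-3-en-1-yl)-1,3-dioxolane | CC(C)=CCCC1(C)OCCO1 | intermediate
5 | (E)-2-methyl-5-(2-methyl-1,3-dioxolan-2-yl)pent-2-en-1-ol | OC/C(C)=C/CCC1(C)OCCO1 | intermediate
6 | (E)-2-methyl-5-(2-methyl-1,3-dioxolan-2-yl)pent-2-enal | O=C/C(C)=C/CCC1(C)OCCO1 | intermediate
7 | (E)-2-methyl-2-(4-methylhexa-3,5-dien-1-yl)-1,3-dioxolane | C=C/C(C)=C/CCC1(C)OCCO1 | intermediate
8 | (E)-3-methyl-6-(2-methyl-1,3-dioxolan-2-yl)hex-3-en-1-ol | OCC/C(C)=C/CCC1(C)OCCO1 | intermediate
9 | (E)-2-(6-iodo-4-methylhex-3-en-1-yl)-2-methyl-1,3-dioxolane (C2', C1', C10', C5'–C9'; C8' as dioxolane) | ICC/C(C)=C/CCC1(C)OCCO1 | intermediate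
10 | (E)-[3-methyl-6-(2-methyl-1,3-dioxolan-2-yl)hex-3-en-1-yl]lithium | [Li]CC/C(C)=C/CCC1(C)OCCO1 | intermediate
11 | (E)-[3-methyl-6-(2-methyl-1,3-dioxolan-2-yl)hex-3-en-1-yl]magnesium bromide | Br[Mg]CC/C(C)=C/CCC1(C)OCCO1 | intermediate
12 | (13R,14R)-13,14-dihydroxy 8-ketone: 17-norlabdan-8-one joined at C14 to C2' of the E-alkenyl dioxolane chain (present as its bromomagnesium alkoxide) | C[C@@](O)(CC[C@@H]1[C@@]2(C)CCCC(C)(C)[C@@H]2CCC1=O)[C@H](O)CC/C(C)=C/CCC1(C)OCCO1 | intermediate
13 | (8S,13R,14R)-8,13,14-triol ketal: axial 8β-OH, equatorial 8α-CH3, E-C5'=C10' alkene, C8' dioxolane | C[C@@](O)(CC[C@@H]1[C@@]2(C)CCCC(C)(C)[C@@H]2CC[C@]1(C)O)[C@H](O)CC/C(C)=C/CCC1(C)OCCO1 | intermediate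
14 | (13R,14R)-13,14-cyclic carbonate of 13, 8β-OH free | C[C@]1(CC[C@@H]2[C@@]3(C)CCCC(C)(C)[C@@H]3CC[C@]2(C)O)OC(=O)O[C@@H]1CC/C(C)=C/CCC1(C)OCCO1 | intermediate
15 | 8-O-triethylsilyl ether of 14 | C[C@]1(CC[C@@H]2[C@@]3(C)CCCC(C)(C)[C@@H]3CC[C@]2(C)O[Si](CC)(CC)CC)OC(=O)O[C@@H]1CC/C(C)=C/CCC1(C)OCCO1 | intermediate
16 | methyl ketone (C8'=O, C9'H3) with 13,14-carbonate and 8-O-SiEt3 | C[C@]1(CC[C@@H]2[C@@]3(C)CCCC(C)(C)[C@@H]3CC[C@]2(C)O[Si](CC)(CC)CC)OC(=O)O[C@@H]1CC/C(C)=C/CCC(C)=O | intermediate
17 | 2,5-dimethoxybenzaldehyde | COc1ccc(OC)c(C=O)c1 | starting material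
18 | (13R,14R)-13,14-diol methyl ketone, 8-O-SiEt3 | C[C@@](O)(CC[C@@H]1[C@@]2(C)CCCC(C)(C)[C@@H]2CC[C@]1(C)O[Si](CC)(CC)CC)[C@H](O)CC/C(C)=C/CCC(C)=O | intermediate
19 | (13R,14R)-13,14-diol E-aryl enone, C8'(=O)–C9'H=C11'H–(2,5-dimethoxyphenyl), 8-O-SiEt3 | C[C@@](O)(CC[C@@H]1[C@@]2(C)CCCC(C)(C)[C@@H]2CC[C@]1(C)O[Si](CC)(CC)CC)[C@H](O)CC/C(C)=C/CCC(=O)/C=C/c1cc(OC)ccc1OC | intermediate
20 | (13R,14R)-13-hydroxy 14-methanesulfonate of 19 | C[C@@](O)(CC[C@@H]1[C@@]2(C)CCCC(C)(C)[C@@H]2CC[C@]1(C)O[Si](CC)(CC)CC)[C@H](OS(C)(=O)=O)CC/C(C)=C/CCC(=O)/C=C/c1cc(OC)ccc1OC | intermediate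
21 | (13R,14S)-cis-13,14-oxirane (C12 and C2' cis) E-aryl enone, 8-O-SiEt3 | C[C@]1(CC[C@@H]2[C@@]3(C)CCCC(C)(C)[C@@H]3CC[C@]2(C)O[Si](CC)(CC)CC)O[C@H]1CC/C(C)=C/CCC(=O)/C=C/c1cc(OC)ccc1OC | intermediate
22 | cyclisation precursor: (13R,14S)-cis-oxirane, E-C5'=C10' alkene, Z-C8'(OSiEt3)=C9'H–CH2(2,5-dimethoxyphenyl), 8-O-SiEt3 | C[C@]1(CC[C@@H]2[C@@]3(C)CCCC(C)(C)[C@@H]3CC[C@]2(C)O[Si](CC)(CC)CC)O[C@H]1CC/C(C)=C/CC/C(O[Si](CC)(CC)CC)=C/Cc1cc(OC)ccc1OC | intermediate
23 | 3'β-hydroxy-8'-oxo bis-decalin: 4'α-CH3, 4'β (axial) C12 arm, 5'α-H, 10'β-CH3, 9'β-(2,5-dimethoxybenzyl), 8-O-SiEt3 | O=C1CC[C@H]2[C@@](C)(CC[C@@H]3[C@@]4(C)CCCC(C)(C)[C@@H]4CC[C@]3(C)O[Si](CC)(CC)CC)[C@@H](O)CC[C@]2(C)[C@H]1Cc1cc(OC)ccc1OC | intermediate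
24 | 3'β-O-(imidazol-1-ylthiocarbonyl) derivative of 23 | O=C1CC[C@H]2[C@@](C)(CC[C@@H]3[C@@]4(C)CCCC(C)(C)[C@@H]4CC[C@]3(C)O[Si](CC)(CC)CC)[C@@H](OC(=S)n3ccnc3)CC[C@]2(C)[C@H]1Cc1cc(OC)ccc1OC | intermediate
25 | 3'-deoxy 8'-ketone, 8-O-SiEt3 | O=C1CC[C@H]2[C@@](C)(CC[C@@H]3[C@@]4(C)CCCC(C)(C)[C@@H]4CC[C@]3(C)O[Si](CC)(CC)CC)CCC[C@]2(C)[C@H]1Cc1cc(OC)ccc1OC | intermediate
26 | Δ7'-enol trifluoromethanesulfonate (C8'–OTf), 8-O-SiEt3 | O=S(=O)(OC1=CC[C@H]2[C@@](C)(CC[C@@H]3[C@@]4(C)CCCC(C)(C)[C@@H]4CC[C@]3(C)O[Si](CC)(CC)CC)CCC[C@]2(C)[C@H]1Cc1cc(OC)ccc1OC)C(F)(F)F | intermediate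
27 | 8'-methyl-Δ7' alkene, 8-O-SiEt3, aryl dimethyl ether | CC1=CC[C@H]2[C@@](C)(CC[C@@H]3[C@@]4(C)CCCC(C)(C)[C@@H]4CC[C@]3(C)O[Si](CC)(CC)CC)CCC[C@]2(C)[C@H]1Cc1cc(OC)ccc1OC | intermediate
28 | hydroquinone dimethyl ether of the aglycone, free axial 8β-OH | CC1=CC[C@H]2[C@@](C)(CC[C@@H]3[C@@]4(C)CCCC(C)(C)[C@@H]4CC[C@]3(C)O)CCC[C@]2(C)[C@H]1Cc1cc(OC)ccc1OC | intermediate
29 | 2-substituted 1,4-benzoquinone of the aglycone | CC1=CC[C@H]2[C@@](C)(CC[C@@H]3[C@@]4(C)CCCC(C)(C)[C@@H]4CC[C@]3(C)O)CCC[C@]2(C)[C@H]1CC1=CC(=O)C=CC1=O | intermediate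
30 | free hydroquinone of the aglycone | CC1=CC[C@H]2[C@@](C)(CC[C@@H]3[C@@]4(C)CCCC(C)(C)[C@@H]4CC[C@]3(C)O)CCC[C@]2(C)[C@H]1Cc1cc(O)ccc1O | intermediate
31 | CNP0471499.2, hydroquinone bis(hydrogen sulfate) | CC1=CC[C@H]2[C@@](C)(CC[C@@H]3[C@@]4(C)CCCC(C)(C)[C@@H]4CC[C@]3(C)O)CCC[C@]2(C)[C@H]1Cc1cc(OS(=O)(=O)O)ccc1OS(=O)(=O)O | target

Total step count: 23. Longest linear sequence: 22 steps (from 3 to 31: steps 2–7, then steps 8–23).

Steps most likely to fail

Step 16. The activated oxirane may be consumed before the alkene engages (1,2-hydride shift to a C3' ketone, elimination, or attack by O8 with loss of silyl). The axial placement of the long C12 arm may also slow the chair–chair fold, and the enol ether may be protodesilylated so that the cascade ends after ring A'. The fallback keeps the oxirane trigger but replaces the acid-labile oxygen terminator by a carbon-based allylsilane, and introduces the C8' carbonyl afterwards by alkene cleavage. It sets out from 22. CsF and PhNTf2 in DME at rt convert the silyl enol ether, with its position and geometry retained, into the Z-enol triflate F1. Pd(PPh3)4-catalysed coupling with Me3SiCH2MgCl gives the Z-allylsilane F2, in which C7' is still trans to C11'. MeAlCl2 or BF3·OEt2 in CH2Cl2 at −78 °C then effects the allylsilane-terminated oxirane/alkene bicyclisation; loss of Me3Si from the β-silyl C8' cation gives the 3'β-hydroxy 8'(12')-methylidene bis-decalin F3. Cleavage of the exocyclic alkene with OsO4 (cat.) and NaIO4 in the presence of 2,6-lutidine rejoins the route at ketone 23, where C9' can still be equilibrated by base to the equatorial epimer.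

Step 8. Facial selectivity in the aldehyde addition may be poor, because chelated and open transition states compete and the CH3 and CH2 groups on C13 differ little in size; the first Grignard reagent may also enolise or attack the 8-ketone. The fallback sets C14 by reagent control instead of substrate control. It sets out from 13 as its C14 epimer mixture. Dess–Martin periodinane (NaHCO3, CH2Cl2) oxidises only the secondary carbinol to the (13R)-8β,13-dihydroxy 14-ketone F4. Reduction with catecholborane under (S)-2-methyl-CBS-oxazaborolidine catalysis (toluene, −78 °C), with quaternary C13 as the large group and C2'H2 as the small one, should return the 14R alcohol, that is triol 13, which continues with step 9.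

Step 23. Sulfation of the more hindered phenol next to the benzylic carbon may be incomplete, the hydroquinone may be oxidised by air in pyridine, and sulfate may be lost by acid-catalysed hydrolysis (or water lost at C8) when the salt is turned into the free acid. The fallback uses protected sulfate diesters that can be purified as neutral compounds. It sets out from 30. 2,2,2-Trichloroethyl chlorosulfate with Et3N and DMAP in THF gives the bis(2,2,2-trichloroethyl sulfate) F5. Zn dust and HCO2NH4 in MeOH remove both trichloroethyl groups by reductive elimination, and the same cold cation exchange gives 31.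

Further compounds

F1 | step 16 | Z-enol trifluoromethanesulfonate at C8'=C9' (cis-oxirane, E-alkene and 8-O-SiEt3 retained) | C[C@]1(CC[C@@H]2[C@@]3(C)CCCC(C)(C)[C@@H]3CC[C@]2(C)O[Si](CC)(CC)CC)O[C@H]1CC/C(C)=C/CC/C(OS(=O)(=O)C(F)(F)F)=C/Cc1cc(OC)ccc1OC
F2 | step 16 | Z-allylsilane, C8'(CH2SiMe3)=C9'H–CH2(2,5-dimethoxyphenyl), cis-oxirane and 8-O-SiEt3 retained | C[C@]1(CC[C@@H]2[C@@]3(C)CCCC(C)(C)[C@@H]3CC[C@]2(C)O[Si](CC)(CC)CC)O[C@H]1CC/C(C)=C/CC/C(C[Si](C)(C)C)=C/Cc1cc(OC)ccc1OC
F3 | step 16 | 3'β-hydroxy-8'(12')-methylidene bis-decalin, 8-O-SiEt3 | C=C1CC[C@H]2[C@@](C)(CC[C@@H]3[C@@]4(C)CCCC(C)(C)[C@@H]4CC[C@]3(C)O[Si](CC)(CC)CC)[C@@H](O)CC[C@]2(C)[C@H]1Cc1cc(OC)ccc1OC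
F4 | step 8 | (8S,13R)-8,13-dihydroxy 14-ketone with E-alkene and C8' dioxolane | C[C@@](O)(CC[C@@H]1[C@@]2(C)CCCC(C)(C)[C@@H]2CC[C@]1(C)O)C(=O)CC/C(C)=C/CCC1(C)OCCO1
F5 | step 23 | bis(2,2,2-trichloroethyl sulfate) diester of hydroquinone 30 | CC1=CC[C@H]2[C@@](C)(CC[C@@H]3[C@@]4(C)CCCC(C)(C)[C@@H]4CC[C@]3(C)O)CCC[C@]2(C)[C@H]1Cc1cc(OS(=O)(=O)OCC(Cl)(Cl)Cl)ccc1OS(=O)(=O)OCC(Cl)(Cl)Cl
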